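**Plan**
Cuts: first O1–C8a of ring C, an aryl C–O bond made at a C–H position instead of the usual O1–C2 dehydration. The second cut is C2–C3 of the three-carbon bridge, which leads back through an aryl ester to a ring A acetophenone and a ring B benzoic acid.
Enabling feature: ring A carries its C5–OH and C8–OMe in a 1,4-relationship. Two-electron oxidation in methanol therefore turns it into a cyclohexadienone with C5 as carbonyl and C8 as dimethyl ketal. In that dienone the hydrogen-bearing C8a sits at the β-end of an enone shared by C5=O and the exocyclic C4=O.
Forward order: rings A and B are bought intact. The bridge is joined by O-aroylation at the C5 oxygen and a Baker–Venkataraman O-to-C shift (C2–C3). Ring C closes last, by anodic dearomatisation of ring A, addition of the C2 enol oxygen to C8a and loss of methanol.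
Stereochemistry: the target is achiral. The one transient stereocentre (C8a of the cyclised adduct) forms racemic and vanishes on rearomatisation.

Key step: step 4

Remark: flavone numbering (O1, C2, C3, C4, C4a, C5–C8, C8a) is used for all open-chain and dearomatised intermediates, and the diketone phenol is drawn as its diketo tautomer although it should exist largely as the chelated enol.

Step 1
Reactants: 1 2,3,4-trimethoxybenzoic acid
Product: 2 2,3,4-trimethoxybenzoyl chloride
Conditions: (COCl)2, DMF (cat.), CH2Cl2, 0 °C → rt; concentrate, use crude
Reagents that add atoms: oxalyl chloride, O=C(Cl)C(=O)Cl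
Why: DMF-catalysed acid chloride formation through the Vilsmeier-type chloroiminium salt is routine for alkoxybenzoic acids, and the three aryl methyl ethers are inert under these mild, Lewis-acid-free conditions.

Step 2
Reactants: 2 2,3,4-trimethoxybenzoyl chloride; 3 2'-hydroxy-4',5'-dimethoxyacetophenone
Product: 4 2-acetyl-4,5-dimethoxyphenyl 2,3,4-trimethoxybenzoate
Conditions: Et3N, DMAP (cat.), CH2Cl2, 0 °C → rt
Reagents that add atoms: none
Why: DMAP-catalysed O-acylation (nucleophilic-catalysis esterification) of the single phenolic hydroxyl by an acid chloride is the standard entry to a Baker–Venkataraman substrate, the acylpyridinium salt being reactive enough to overcome the hydrogen bond between the phenol and the acetyl carbonyl.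

Step 3
Reactants: 4 2-acetyl-4,5-dimethoxyphenyl 2,3,4-trimethoxybenzoate
Product: 5 1-(2-hydroxy-4,5-dimethoxyphenyl)-3-(2,3,4-trimethoxyphenyl)propane-1,3-dione
Conditions: KOH (powdered), pyridine, 50 °C; then cold 10% aq. AcOH
Reagents that add atoms: none
Why: Baker–Venkataraman rearrangement: the acetyl enolate attacks the neighbouring ester carbonyl through a six-membered cyclic alkoxide that collapses with release of the phenolate, forming C2–C3, and the cold weakly acidic quench returns the free diketone phenol without triggering cyclodehydration.

Step 4
Reactants: 5 1-(2-hydroxy-4,5-dimethoxyphenyl)-3-(2,3,4-trimethoxyphenyl)propane-1,3-dione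
Product: 8 serpyllin (5-hydroxy-7,8-dimethoxy-2-(2,3,4-trimethoxyphenyl)-4H-chromen-4-one), via quinone monoketal 6 (not isolated), via dihydrochromenone adduct 7 (not isolated)
Conditions: graphite anode, Pt cathode, undivided cell, LiClO4 (0.1 M), 2,6-lutidine, MeOH, 0 °C, constant current, 2.1 F/mol; then current off, AcOH, 0 °C → rt
Reagents that add atoms: methanol, CO
Why: Proposed new method: the electron-rich 4-methoxyphenol of ring A should be the most easily oxidised site of 5, so two-electron anodic oxidation with capture of methanol at C8 (para to the C5 oxygen, where the resident methoxy group stabilises the phenoxenium charge) should give dienone ketal 6, which is the established anodic route from 4-methoxyphenols to quinone monoketals. In 6 the C4a=C8a double bond is an alkylidene 1,3-dicarbonyl unit, and the enol oxygen on C2 should add to C8a in a 6-endo-trig oxa-Michael closure of ring C (equivalently an oxa-6π electrocyclisation of the O=C2–C3=C4(OH)–C4a=C8a oxatriene) to give 7. Once the current is off, acetic acid ionises the C8 ketal, the C8a hydrogen is lost from the resulting oxocarbenium (Wheland-type) ion and ring A returns to the arene with C5–OH and C8–OMe in place; the closest known reaction type is addition–elimination of nucleophiles on acyl-activated quinone monoketals, which has not been used to close a pyranone ring from a diketone enol. The only new stereocentre, C8a of 7, forms racemic and is erased by the elimination, so no stereocontrol is required. The selectivity needed is O1–C8a closure instead of dehydrative closure through the C5 oxygen (which would give the 6,7-dimethoxy isomer): the cold lutidine-buffered electrolyte keeps 5 open, the oxidation itself converts the C5 oxygen into a non-nucleophilic carbonyl, C3 could reach C8a only through a four-membered ring, and C7 is a deactivated vinylogous ester position. Holding the material at the dearomatised stage of 6 and 7 until electrolysis is over also shields the product, itself a 4-methoxyphenol, from a second oxidation.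

**Compound list**
1 | 2,3,4-trimethoxybenzoic acid | COc1ccc(C(=O)O)c(OC)c1OC | starting material
2 | 2,3,4-trimethoxybenzoyl chloride | COc1ccc(C(=O)Cl)c(OC)c1OC | intermediate
3 | 2'-hydroxy-4',5'-dimethoxyacetophenone | CC(=O)c1cc(OC)c(OC)cc1O | starting material
4 | 2-acetyl-4,5-dimethoxyphenyl 2,3,4-trimethoxybenzoate | CC(=O)c1cc(OC)c(OC)cc1OC(=O)c1ccc(OC)c(OC)c1OC | intermediate
5 | 1-(2-hydroxy-4,5-dimethoxyphenyl)-3-(2,3,4-trimethoxyphenyl)propane-1,3-dione | COc1ccc(C(=O)CC(=O)c2cc(OC)c(OC)cc2O)c(OC)c1OC | intermediate
6 | 1-(3,3,4-trimethoxy-6-oxocyclohexa-1,4-dien-1-yl)-3-(2,3,4-trimethoxyphenyl)propane-1,3-dione (quinone monoketal) | COc1ccc(C(=O)CC(=O)C2=CC(OC)(OC)C(OC)=CC2=O)c(OC)c1OC | intermediate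
7 | 5-hydroxy-7,8,8-trimethoxy-2-(2,3,4-trimethoxyphenyl)-8,8a-dihydro-4H-chromen-4-one (racemic at C8a, drawn as the C4a=C5 enol) | COc1ccc(C2=CC(=O)C3=C(O)C=C(OC)C(OC)(OC)C3O2)c(OC)c1OC | intermediate
8 | serpyllin, 5-hydroxy-7,8-dimethoxy-2-(2,3,4-trimethoxyphenyl)-4H-chromen-4-one | COc1ccc(-c2cc(=O)c3c(O)cc(OC)c(OC)c3o2)c(OC)c1OC | target

Total step count: 4.
Longest linear sequence: 4 steps (1 → 2 → 4 → 5 → 8).

**Steps most likely to fail**

1. Step 4.
- Risks: Solvent methanol may add to C8a faster than the enol oxygen. The diketone enol may be oxidised alongside ring A. Ring A may be oxidised a second time if rearomatisation starts during electrolysis. Cathodic back-reduction of the ketal would only cost current.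
- Fallback (known chemistry), setting out from 2 and coming back at 8: The oxygen at C8a is bought instead of installed. 2'-Hydroxy-3',4',6'-trimethoxyacetophenone F1 (purchased) is treated with excess LiN(SiMe3)2 in THF at −78 °C and then with 2, a direct C-acylation. This should give 1-(2-hydroxy-3,4,6-trimethoxyphenyl)-3-(2,3,4-trimethoxyphenyl)propane-1,3-dione F2. Cyclodehydration through its only free hydroxyl (H2SO4 cat., AcOH, heat) should give 5,7,8-trimethoxy-2-(2,3,4-trimethoxyphenyl)-4H-chromen-4-one F3. BCl3 in CH2Cl2 (−78 → 0 °C), chelated between the C4 carbonyl and the C5 oxygen, should then remove only the C5 methyl group to give 8.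

2. Step 3.
- Risks: Hydroxide may cleave the aryl ester in competition with the acyl shift. Ring closure through the C5 oxygen may begin during the quench.
- Fallback, setting out from 3 (together with 2) and coming back at 5: The O-to-C transfer is replaced by an intermolecular C-acylation. Compound 3 is deprotonated at both the phenol and the methyl group with excess LiN(SiMe3)2 in THF at −78 °C. The more reactive enolate carbon is then acylated with 2. Any O-acylated material should rearrange under the excess base, and a cold dilute AcOH quench should deliver 5 without passing through isolated 4.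

3. Step 2.
- Risks: O-acylation of the hydrogen-bonded phenol by the ortho-substituted aroyl chloride may be sluggish, and the acid chloride may be lost to hydrolysis.
- Fallback, setting out from 1 and coming back at 5: O-acylation is avoided altogether. Fischer esterification of 1 (MeOH, H2SO4 cat., reflux) should give methyl 2,3,4-trimethoxybenzoate F4. A crossed Claisen condensation of F4 with 3 (NaH in excess, THF, reflux; cold dilute AcOH quench) should form C2–C3 directly and deliver 5.

**Further compounds**
F1 | step 4 | 2'-hydroxy-3',4',6'-trimethoxyacetophenone | CC(=O)c1c(O)c(OC)c(OC)cc1OC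
F2 | step 4 | 1-(2-hydroxy-3,4,6-trimethoxyphenyl)-3-(2,3,4-trimethoxyphenyl)propane-1,3-dione | COc1ccc(C(=O)CC(=O)c2c(O)c(OC)c(OC)cc2OC)c(OC)c1OC
F3 | step 4 | 5,7,8-trimethoxy-2-(2,3,4-trimethoxyphenyl)-4H-chromen-4-one | COc1ccc(-c2cc(=O)c3c(OC)cc(OC)c(OC)c3o2)c(OC)c1OC
F0 | step 3 | none | none
F4 | step 2 | methyl 2,3,4-trimethoxybenzoate | COC(=O)c1ccc(OC)c(OC)c1OC
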